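I nearly read the flat tops of the earlier curves straight across to Saturday's, Monday's and Thursday's, and that was the trap: a cold flask may still be climbing when it is read.

| flask | starting material | partner | protic impurity | temperature | remark | time |
|---|---|---|---|---|---|---|
| beta | 1 M | 1.3 equiv | 0.25 M | 2 °C | run made earlier |  |
| theta | 1 M | 1.3 equiv | 0.38 M | 30 °C | run made earlier |  |
| eta | 1.5 M | 1.3 equiv | 0.50 M | 2 °C | run made earlier |  |
| Saturday's | 1.0 M | 1.30 equiv | 0.500 M | 15 °C |  | 20 h |
| Monday's | 1.0 M | 1.30 equiv | 0.500 M | 40 °C |  | 20 h |
| Thursday's | 1.0 M | 1.30 equiv | 0.500 M | −10 °C |  | 20 h |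

- beta (time / h: target / %): 1.50: 4; 5.00: 3; 10.0: 10; 12.0: 6; 20.0: 11; 25.0: 14; 30.0: 14
- theta (time / h: target / %): 0.667: 8; 1.00: 14; 1.33: 13; 2.50: 16; 3.00: 21; 5.00: 25; 8.00: 29
- eta (time / h: target / %): 2.50: 4; 5.00: 2; 10.0: 10; 15.0: 6; 30.0: 13

(standard deviation of a reading: 2 percentage points)

- the earlier runs were read with a standard deviation of 2 percentage points

- the flask with the highest amount of target, in percent of the starting material charged ("all alike" if they lie within 1.5 percentage points) (Saturday's / Monday's / Thursday's / all alike)
- final target, as a percentage of the starting material charged, in Saturday's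
- final target, as a percentage of the starting material charged, in Monday's
- final target, as a percentage of the starting material charged, in Thursday's

I set two extremes above each new flask, both of them ceilings. A finished flask stands on its plateau, the selectivity at full conversion. A flask caught early still lies on its first straight line, the plateau times run time over settling time, where the settling time is the time in which the gap to the plateau shrinks by a factor e. The real curve bends away from that line, so it lies below both extremes.

The beta run had a plateau near 14.0 % and a settling time of about 13.0 h. The theta run reached 29 % with a settling time of about 2.71 h; both are readings and carry their scatter. Eta differed from beta in protic impurity and in starting material at once, so its 13 % against beta's 14 % isolated neither setting, and my reckoning simply carried no term for the impurity.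

Stepping both quantities by a constant factor per degree, I got a settling time of 25.4 h for Thursday's and 1.55 h for Monday's. Saturday's came to 6.27 h. Thursday's plateau came to 10.2 % and its straight line to 8.06 %, and the curve under them gave 5.58 %. Saturday's gave 18.8 %. Monday's run was far longer than my settling time for it, so I put it on its plateau at 37.6 %, the highest of my figures.

The forecast gave 17 % (11 % to 24 %) for Saturday's, 33 % (23 % to 43 %) for Monday's and 5 % (2 % to 10 %) for Thursday's, and chose Monday's: “The hottest flask wins”. My Monday's figure was higher than its central value.

The flasks gave 19.3 % in Saturday's, 32.2 % in Monday's and 3.65 % in Thursday's, so Monday's led, by 13 points over Saturday's.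

    starting material + partner → target (k = 8.70 × 10⁻⁵ M⁻¹ s⁻¹, Ea = 70.0 kJ mol⁻¹)
    starting material + 2 partner → side product (k = 5.60 × 10⁻⁵ M⁻² s⁻¹, Ea = 48.0 kJ mol⁻¹)
    starting material + protic impurity → quenched substrate (k = 8.70 × 10⁻⁴ M⁻¹ s⁻¹, Ea = 75.0 kJ mol⁻¹)
    partner → decomposed reagent (k = 2.90 × 10⁻⁶ s⁻¹, Ea = 110 kJ mol⁻¹)
    (constants at 40 °C)

Monday's run lasted 12.9 of my settling times, and its target stood at 31.5 % after 10.0 h and 32.2 % after 20.0 h. Thursday's reached 29.4 % of the 12.4 % it showed after 200 h, when 20.4 % of its starting material still stood; taken as a top all the same, that figure reads as a settling time of 57.6 h, twice mine and longer than its run. Carried to Thursday's read at 3.0 d, that settling time gives 8.85 %, and that flask stood at 8.22 %.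

The data were computed from invented constants, noise included.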